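## Structural features

The target is a phenylcoumaran-type neolignan: a 2,3-dihydrobenzofuran whose benzene ring A (C3a to C7a) carries a methoxy group at C7 and an (E)-propenoic acid at C5, whose C2 bears a 4-hydroxy-3,5-dimethoxyphenyl (syringyl) ring and whose C3 bears a hydroxymethyl group. The only stereocentres are the adjacent C2 (S) and C3 (R); reading the stereodescriptors places the aryl group and the CH2OH on opposite faces of the five-membered ring, the thermodynamically preferred trans arrangement. The fragile groups are the free syringyl phenol para to C2 (as phenoxide it can expel O1 through a para-quinone methide, and under acid the same C2–O1 bond can ionise), the (E)-acrylic acid (sensitive to hydrogenation, conjugate addition and light) and the primary alcohol. The real difficulty is absolute control of two contiguous benzylic stereocentres lying between two electron-rich arenes, while never having both of them labile at once: C3 can epimerise only while it is alpha to a carbonyl group, C2 only once the phenol is free. The key step exploits the C2–C3 bond: C2 is a benzylic ether carbon (O1–CH–aryl), and C3 is bonded to ring A and to a carbon that can stand at the ester oxidation level, so C3 can be a donor/acceptor carbene and C2 the CH2 of an aryl benzyl ether. The ether oxygen O1 then holds that CH2 exactly five atoms from the carbene carbon, the ideal distance for ring-forming C–H insertion. The rest of the skeleton maps onto two cheap C6–C1 aromatic aldehydes, a two-carbon diazoacetate and a two-carbon acid unit.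

## Logic of the disconnections

15 back to 14. No skeletal bond is cut; the phenolic O–H is exchanged for an O–Si bond. The free phenol is the trigger for quinone-methide opening at C2, so it should appear only in the last, near-neutral operation. The gain is that every earlier basic or warm step sees an inert aryl silyl ether. The demand is a final unmasking that leaves the acrylic acid, the alcohol and both stereocentres alone.

14 back to 12. The Cα=Cβ double bond of the side chain is cut, which removes a CH–CO2H unit and leaves the aldehyde on C5 of ring A. An aldehyde is the simplest handle that can be carried masked through the ring-forming chemistry. The forward step must be an (E)-selective, decarboxylative condensation that tolerates the free CH2OH and the aryl silyl ether.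

12 back to 10 (through 11). No C–C bond is cut: C3–CH2OH is traced back to C3–CO2Et and the C5 aldehyde to its dioxolane. The ester is what makes C3 both carbene-capable and epimerisable, and the acetal hides the aldehyde from carbenoid and hydride. The gain is that 10 is the direct product of the ring-forming step. The demand is a hydride reduction that spares acetal and silyl ether, followed by a hydrolysis that spares the silyl ether and the benzylic C2–O1 bond; from here on C3 is configurationally fixed.

10 back to 8 (through 9). The C2–C3 bond is cut, the dihydrofuran ring opens and both stereocentres vanish, leaving an achiral aryl benzyl ether that carries a diazoacetate on ring A. This is the largest single simplification in the route. The forward step must replace one of two enantiotopic benzylic hydrogens under catalyst control, at the ether CH2 and nowhere else, and C3 must then be equilibrated to trans while C2 stays untouched.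

8 back to 6 and 7. The bond between ring A and the diazo carbon is cut. The diazo function is then bought ready-made, with no arylacetic acid synthesis and no diazo transfer. The demand is a cross-coupling at the C–H bond of the diazo compound that keeps N2 in place and works next to a bulky ortho ether.

6 back to 2 and 5. The benzylic CH2–O bond is cut, which gives two aromatic halves of similar size and makes the route convergent. The forward step must O-alkylate a phenol flanked by iodine and methoxy under conditions mild enough for the acetal and the silyl ether. A redox condensation of the benzylic alcohol is preferred to a separate benzylic halide, which saves one step and avoids an ionisation-prone alkylating agent.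

2 back to 1, and 5 back to 4 and then 3. Only protecting-group and redox adjustments remain: the acetal C–O bonds, the O–Si bond and the benzylic C–H bond from carbonyl reduction. Both starting materials already carry every ring substituent in the right place, so no aromatic substitution chemistry is needed.

## Other disconnections considered

Alternative 1: The cut removes ring A: C3a–C4 and C7–C7a are disconnected, so that O1, C2, C3, C3a and C7a come from the trans lactone A2, (4R,5S)-5-[3,5-dimethoxy-4-(methoxymethoxy)phenyl]-4-[(methoxymethoxy)methyl]oxolan-2-one, and the other four ring carbons from the bromopyrone A3, methyl 3-bromo-2-oxo-2H-pyran-5-carboxylate. In the forward step the silyl ketene acetal of A2 would add as an electron-rich two-carbon partner across C3 and C6 of the electron-poor pyrone A3 (lactone α-carbon to C6, acetal carbon to C3). The bridged adduct would lose CO2 and then silanol to aromatise to A1, methyl (2S,3R)-trans-7-bromo-2-[3,5-dimethoxy-4-(methoxymethoxy)phenyl]-3-[(methoxymethoxy)methyl]-2,3-dihydrobenzofuran-5-carboxylate.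
- In favour: both stereocentres are made on a small lactone by substrate control and neither is alpha to the enolised carbonyl, so they should pass through the benzannulation intact. No diazo compound and no late enantioselective catalysis is needed. On stereochemical security and on hazard this alternative is the better plan.
- Against: ring A arrives with the wrong substituents. The C7 bromide must become a methoxy group next to the ring oxygen, the C5 ester must be taken to the aldehyde level, and two methoxymethyl ethers must be removed with acid from a product whose C2–O1 bond becomes acid-labile once the phenol is free. Enantioenriched A2 itself needs a multi-step asymmetric preparation.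
- Comparison: on structure the chosen plan buys ring A with all three substituents already correct. On mechanism both key steps are concerted or nearly so and about equally predictable. On step economy the chosen plan should be shorter by several steps.

Alternative 2: Two bonds are cut at once, C2–aryl and C3–CH2, leading back to the benzofuran A5, 2-(7-methoxy-1-benzofuran-5-yl)-1,3-dioxolane, the syringyl boronate A6, 2-[3,5-dimethoxy-4-(triisopropylsilyloxy)phenyl]-4,4,5,5-tetramethyl-1,3,2-dioxaborolane, and an allyl electrophile. In the forward step A5, lithiated at C2, would form an ate complex with A6. Attack of C3 on a chiral π-allyl complex of divalent palladium would trigger the 1,2-shift of the syringyl group from boron to C2 on the opposite face, giving A4, 2-[(2S,3S)-3-allyl-2-[3,5-dimethoxy-4-(triisopropylsilyloxy)phenyl]-5-(1,3-dioxolan-2-yl)-7-methoxy-2,3-dihydrobenzofuran-2-yl]-4,4,5,5-tetramethyl-1,3,2-dioxaborolane.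
- In favour: the step is convergent, makes two bonds and two stereocentres from flat aromatic partners, and the anti addition across C2–C3 makes the trans relationship inherent. On diastereocontrol it is the better plan, since no epimerisation is needed. On the choice of aromatic building blocks it is the equal of the chosen plan.
- Against: A4 carries boron on a fully substituted C2 that must be replaced by hydrogen with retention. The allyl group has two carbons too many, so alkene isomerisation, oxidative cleavage in the presence of two electron-rich arenes, and reduction would follow. The unsubstituted allyl unit is symmetrical, so the ligand has to distinguish the faces of the bulky ate complex, and a hindered, electron-rich aryl group has to migrate.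
- Comparison: on structure the chosen plan delivers C3 already at the right carbon count and C2 already bearing hydrogen. On mechanism the chosen insertion rests on a closer substrate analogy. On step economy the alternative spends about four extra operations after its key step.

Alternative 3: The O1–C2 bond is cut, leading back to the diarylpropanol A8, (2R)-2-(5-bromo-2-hydroxy-3-methoxyphenyl)-3-(4-hydroxy-3,5-dimethoxyphenyl)propan-1-ol. In the forward step Ag2O would oxidise the syringyl phenol of A8 to the para-quinone methide. The ring A phenol would then add to the methide carbon in a 5-exo-trig closure, with the aryl group settling trans to the CH2OH group, to give A7, (2S,3R)-trans-5-bromo-2-(4-hydroxy-3,5-dimethoxyphenyl)-3-(hydroxymethyl)-7-methoxy-2,3-dihydrobenzofuran.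
- In favour: the closure is biomimetic and mild, needs no phenol protection, and places C2 under the same thermodynamic preference that operates in the target. The C5 bromide would allow the side chain to be attached in one Mizoroki–Heck coupling with an acrylate partner. In protecting-group economy and brevity of the endgame it is the better plan, and in the reliability of the trans outcome it is the equal of the chosen plan.
- Against: the single stereocentre of A8 has to be installed beforehand, for example by an auxiliary-controlled benzylation of an arylacetic acid derivative that is itself not a simple purchase. The oxidant must discriminate between two phenols, and the ring A guaiacyl phenol can enter radical coupling. The quinone methide can be intercepted by water or by the primary alcohol of another molecule, and silver is used stoichiometrically.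
- Comparison: on structure the chosen plan sets both centres catalytically from purchased aromatic aldehydes. On mechanism the polar quinone-methide closure is simpler but less chemoselective than the insertion. On step economy the two plans are expected to be of similar overall length, the gain at the end of the alternative being offset by the longer preparation of A8.

Key step: step 6

Assumption: for 2-(benzyloxy)aryl diazoacetates the (S)-tert-leucinate catalyst is taken, by analogy with closely related insertions, to favour the 2R series, so the (R)-configured catalyst Rh2(R-PTTL)4 is specified for the 2S target; if the sense on 8 proved opposite, the (S)-catalyst would be used with nothing else changed.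

## Route

Step 1
Reactants: 1 5-iodovanillin (4-hydroxy-3-iodo-5-methoxybenzaldehyde)
Product: 2 4-(1,3-dioxolan-2-yl)-2-iodo-6-methoxyphenol
Conditions: ethylene glycol (5 equiv), TsOH·H2O (2 mol %), toluene, reflux, Dean–Stark; Et3N quench
Reagents that add atoms: ethylene glycol, OCCO
Why: Acid-catalysed acetalisation with azeotropic removal of water, which vanillin-type hydroxybenzaldehydes undergo with the phenol free. Masking the aldehyde first keeps it away from the phosphine/azodicarboxylate pair, the palladium–diazo coupling and the rhodium carbenoid (carbonyl ylide formation).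

Step 2
Reactants: 3 syringaldehyde (4-hydroxy-3,5-dimethoxybenzaldehyde)
Product: 4 3,5-dimethoxy-4-(triisopropylsilyloxy)benzaldehyde
Conditions: TIPSCl (1.3 equiv), imidazole (2.5 equiv), DMF, rt to 40 °C
Reagents that add atoms: chlorotriisopropylsilane (TIPSCl), CC(C)[Si](Cl)(C(C)C)C(C)C
Why: Imidazole-promoted silylation of an acidic phenol. The triisopropylsilyl ether is chosen because, flanked by two methoxy groups, it should resist the amine bases, hydride and dilute acid used later yet fall to fluoride.

Step 3
Reactants: 4 3,5-dimethoxy-4-(triisopropylsilyloxy)benzaldehyde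
Product: 5 [3,5-dimethoxy-4-(triisopropylsilyloxy)phenyl]methanol
Conditions: NaBH4 (0.6 equiv), THF/EtOH, 0 °C
Reagents that add atoms: none
Why: Borohydride reduction of an aromatic aldehyde to the benzylic alcohol. Brief contact at 0 °C leaves the hindered aryl silyl ether intact.

Step 4
Reactants: 2 4-(1,3-dioxolan-2-yl)-2-iodo-6-methoxyphenol; 5 [3,5-dimethoxy-4-(triisopropylsilyloxy)phenyl]methanol
Product: 6 2-[4-{[3,5-dimethoxy-4-(triisopropylsilyloxy)benzyl]oxy}-3-iodo-5-methoxyphenyl]-1,3-dioxolane
Conditions: PPh3 (1.3 equiv), DIAD (1.3 equiv), THF, 0 °C to rt
Reagents that add atoms: none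
Why: Mitsunobu etherification: the phenol, acidified by the ortho iodine, protonates the betaine and its phenoxide displaces the phosphonium-activated primary benzylic alcohol. The neutral conditions preserve the acetal and the silyl ether and avoid isolating an ionisation-prone, lachrymatory benzylic bromide.

Step 5
Reactants: 6 2-[4-{[3,5-dimethoxy-4-(triisopropylsilyloxy)benzyl]oxy}-3-iodo-5-methoxyphenyl]-1,3-dioxolane; 7 ethyl diazoacetate
Product: 8 ethyl 2-diazo-2-[5-(1,3-dioxolan-2-yl)-3-methoxy-2-{[3,5-dimethoxy-4-(triisopropylsilyloxy)benzyl]oxy}phenyl]acetate
Conditions: 7 as commercial toluene solution (1.5 equiv), Pd(PPh3)4 (5 mol %), Ag2CO3 (0.5 equiv), Et3N (1.3 equiv), toluene, rt, dark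
Reagents that add atoms: none
Why: Palladium-catalysed C–H arylation of an acceptor diazo compound: oxidative addition of the aryl iodide to zerovalent palladium, base-assisted palladation of the acidic C–H of the diazoacetate with silver removing iodide, and reductive elimination that keeps the diazo group. The ambient temperature suits acetal, silyl ether and benzylic ether, and the diazoacetate is handled only as a dilute solution and never heated or concentrated.

Step 6
Reactants: 8 ethyl 2-diazo-2-[5-(1,3-dioxolan-2-yl)-3-methoxy-2-{[3,5-dimethoxy-4-(triisopropylsilyloxy)benzyl]oxy}phenyl]acetate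
Product: 10 ethyl (2S,3S)-trans-2-[3,5-dimethoxy-4-(triisopropylsilyloxy)phenyl]-5-(1,3-dioxolan-2-yl)-7-methoxy-2,3-dihydrobenzofuran-3-carboxylate, via cis ester 9 (not isolated)
Conditions: Rh2(R-PTTL)4 [dirhodium tetrakis(N-phthaloyl-(R)-tert-leucinate)] (2 mol %), toluene, −60 °C, slow addition of 8; then DBU (2 equiv), −60 to 40 °C
Reagents that add atoms: none
Why: Rh2(R-PTTL)4 (divalent rhodium) extrudes N2 from 8 to give an electrophilic donor/acceptor carbenoid at the carbon that becomes C3, and this carbon inserts into one C–H bond of the OCH2Ar group five atoms away through a three-centre, hydride-transfer-like transition state in which the C2–C3 bond forms as hydrogen moves to C3 and the catalyst is released. The closest known reaction type is the enantioselective intramolecular 1,5 C–H insertion of 2-(benzyloxy)aryl diazoacetates catalysed by dirhodium phthaloyl-amino-acid carboxylates, which gives cis-2-aryl-2,3-dihydrobenzofuran-3-carboxylates. The dihydrofuran ring (O1, C2, C3, C3a, C7a) is closed by C–C bond formation in a 1,5-insertion mode, the carbene carbon joining the sp3 benzylic carbon with retention at that carbon, five-membered closure being the geometrically preferred ring size for carbenoid insertion. C2 is set by the catalyst: the four phthalimido tert-leucinate ligands form a chiral pocket that selects which of the two enantiotopic benzylic hydrogens is replaced, and the (R)-ligand series is chosen to deliver 2S. C3 is first formed cis to the aryl group in 9 as a consequence of the compact transition state and is then corrected by thermodynamics: DBU reversibly deprotonates C3 (benzylic and alpha to the ester) and reprotonation gives the less strained trans ester 10. C2 is not touched during this equilibration because the silyl-capped phenol cannot open the ring through a quinone methide and beta-elimination of O1 from the C3 enolate is the stereoelectronically poor reverse of a 5-endo-trig closure. The step needs chemoselectivity for the ether CH2 over the acetal C–H, the methoxy C–H bonds, the arenes and carbene dimerisation, and this is secured by proximity (only the ether CH2 can reach the carbene through a five-membered transition state), by activation of that C–H by the adjacent oxygen and the electron-rich aryl group, and by low temperature and slow addition. It also needs the insertion to stay concerted for high enantioselectivity, which the out-of-plane silyloxy group and the two inductively withdrawing meta-methoxy groups favour by tempering the hydridic character of the benzylic C–H bond.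

Step 7
Reactants: 10 ethyl (2S,3S)-trans-2-[3,5-dimethoxy-4-(triisopropylsilyloxy)phenyl]-5-(1,3-dioxolan-2-yl)-7-methoxy-2,3-dihydrobenzofuran-3-carboxylate
Product: 12 (2S,3R)-2-[3,5-dimethoxy-4-(triisopropylsilyloxy)phenyl]-3-(hydroxymethyl)-7-methoxy-2,3-dihydrobenzofuran-5-carbaldehyde, via acetal alcohol 11 (not isolated)
Conditions: LiBH4 (2 equiv), THF, 0 °C to rt; then 1 M HCl (aq), 0 °C to rt
Reagents that add atoms: water, O
Why: LiBH4 reduces the ester to the primary alcohol without touching acetal or aryl silyl ether, which fixes C3 (the descriptor changes from S to R only through the priority rules, the geometry being unchanged). The aqueous acid destroys the remaining hydride well before it hydrolyses the dioxolane, so the liberated aldehyde is not reduced, and dilute acid at rt should leave the silyl ether and the benzylic C2–O1 bond intact.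

Step 8
Reactants: 12 (2S,3R)-2-[3,5-dimethoxy-4-(triisopropylsilyloxy)phenyl]-3-(hydroxymethyl)-7-methoxy-2,3-dihydrobenzofuran-5-carbaldehyde
Product: 14 (E)-3-[(2S,3R)-2-[3,5-dimethoxy-4-(triisopropylsilyloxy)phenyl]-3-(hydroxymethyl)-7-methoxy-2,3-dihydrobenzofuran-5-yl]prop-2-enoic acid, via arylidenemalonic acid 13 (not isolated)
Conditions: malonic acid (3 equiv), pyridine, piperidine (0.1 equiv), 80 °C
Reagents that add atoms: malonic acid, OC(=O)CC(=O)O
Why: Knoevenagel–Doebner condensation: amine-catalysed condensation of the aldehyde with malonic acid, then decarboxylation in pyridine to the thermodynamically favoured (E)-cinnamic acid. The primary alcohol is a spectator, and the silyl cap keeps the syringyl oxygen from becoming a phenoxide that could open the dihydrofuran in hot amine.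

Step 9
Reactants: 14 (E)-3-[(2S,3R)-2-[3,5-dimethoxy-4-(triisopropylsilyloxy)phenyl]-3-(hydroxymethyl)-7-methoxy-2,3-dihydrobenzofuran-5-yl]prop-2-enoic acid
Product: 15 (E)-3-[(2S,3R)-2-(4-hydroxy-3,5-dimethoxyphenyl)-3-(hydroxymethyl)-7-methoxy-2,3-dihydrobenzofuran-5-yl]prop-2-enoic acid
Conditions: Bu4NF (3 equiv), AcOH (3 equiv), THF, 0 °C to rt, dark; dilute HCl work-up
Reagents that add atoms: none
Why: Fluoride-induced cleavage of the aryl silyl ether, driven by the strength of the Si–F bond. The acetic acid buffer keeps the liberated phenol protonated, so neither quinone-methide opening at C2 nor conjugate addition to the acrylic acid is promoted, and no stereocentre is touched.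

## Compound list

1 | 5-iodovanillin (4-hydroxy-3-iodo-5-methoxybenzaldehyde) | COc1cc(C=O)cc(I)c1O | starting material
2 | 4-(1,3-dioxolan-2-yl)-2-iodo-6-methoxyphenol | COc1cc(C2OCCO2)cc(I)c1O | intermediate
3 | syringaldehyde (4-hydroxy-3,5-dimethoxybenzaldehyde) | COc1cc(C=O)cc(OC)c1O | starting material
4 | 3,5-dimethoxy-4-(triisopropylsilyloxy)benzaldehyde | COc1cc(C=O)cc(OC)c1O[Si](C(C)C)(C(C)C)C(C)C | intermediate
5 | [3,5-dimethoxy-4-(triisopropylsilyloxy)phenyl]methanol | COc1cc(CO)cc(OC)c1O[Si](C(C)C)(C(C)C)C(C)C | intermediate
6 | 2-[4-{[3,5-dimethoxy-4-(triisopropylsilyloxy)benzyl]oxy}-3-iodo-5-methoxyphenyl]-1,3-dioxolane | COc1cc(C2OCCO2)cc(I)c1OCc1cc(OC)c(O[Si](C(C)C)(C(C)C)C(C)C)c(OC)c1 | intermediate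
7 | ethyl diazoacetate | CCOC(=O)C=[N+]=[N-] | starting material
8 | ethyl 2-diazo-2-[5-(1,3-dioxolan-2-yl)-3-methoxy-2-{[3,5-dimethoxy-4-(triisopropylsilyloxy)benzyl]oxy}phenyl]acetate | CCOC(=O)C(=[N+]=[N-])c1cc(C2OCCO2)cc(OC)c1OCc1cc(OC)c(O[Si](C(C)C)(C(C)C)C(C)C)c(OC)c1 | intermediate
9 | ethyl (2S,3R)-cis-2-[3,5-dimethoxy-4-(triisopropylsilyloxy)phenyl]-5-(1,3-dioxolan-2-yl)-7-methoxy-2,3-dihydrobenzofuran-3-carboxylate | COc1cc([C@H]2Oc3c(OC)cc(C4OCCO4)cc3[C@H]2C(=O)OCC)cc(OC)c1O[Si](C(C)C)(C(C)C)C(C)C | intermediate (not isolated)
10 | ethyl (2S,3S)-trans-2-[3,5-dimethoxy-4-(triisopropylsilyloxy)phenyl]-5-(1,3-dioxolan-2-yl)-7-methoxy-2,3-dihydrobenzofuran-3-carboxylate | COc1cc([C@H]2Oc3c(OC)cc(C4OCCO4)cc3[C@@H]2C(=O)OCC)cc(OC)c1O[Si](C(C)C)(C(C)C)C(C)C | intermediate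
11 | [(2S,3R)-2-[3,5-dimethoxy-4-(triisopropylsilyloxy)phenyl]-5-(1,3-dioxolan-2-yl)-7-methoxy-2,3-dihydrobenzofuran-3-yl]methanol | COc1cc([C@H]2Oc3c(OC)cc(C4OCCO4)cc3[C@@H]2CO)cc(OC)c1O[Si](C(C)C)(C(C)C)C(C)C | intermediate (not isolated)
12 | (2S,3R)-2-[3,5-dimethoxy-4-(triisopropylsilyloxy)phenyl]-3-(hydroxymethyl)-7-methoxy-2,3-dihydrobenzofuran-5-carbaldehyde | COc1cc([C@H]2Oc3c(OC)cc(C=O)cc3[C@@H]2CO)cc(OC)c1O[Si](C(C)C)(C(C)C)C(C)C | intermediate
13 | 2-{[(2S,3R)-2-[3,5-dimethoxy-4-(triisopropylsilyloxy)phenyl]-3-(hydroxymethyl)-7-methoxy-2,3-dihydrobenzofuran-5-yl]methylidene}propanedioic acid | COc1cc([C@H]2Oc3c(OC)cc(C=C(C(=O)O)C(=O)O)cc3[C@@H]2CO)cc(OC)c1O[Si](C(C)C)(C(C)C)C(C)C | intermediate (not isolated)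
14 | (E)-3-[(2S,3R)-2-[3,5-dimethoxy-4-(triisopropylsilyloxy)phenyl]-3-(hydroxymethyl)-7-methoxy-2,3-dihydrobenzofuran-5-yl]prop-2-enoic acid | COc1cc([C@H]2Oc3c(OC)cc(/C=C/C(=O)O)cc3[C@@H]2CO)cc(OC)c1O[Si](C(C)C)(C(C)C)C(C)C | intermediate
15 | (E)-3-[(2S,3R)-2-(4-hydroxy-3,5-dimethoxyphenyl)-3-(hydroxymethyl)-7-methoxy-2,3-dihydrobenzofuran-5-yl]prop-2-enoic acid | COc1cc([C@H]2Oc3c(OC)cc(/C=C/C(=O)O)cc3[C@@H]2CO)cc(OC)c1O | target

## Step count and least certain steps

Total step count: 9. Longest linear sequence: 8 steps (from 3 through steps 2 to 9); the branch from 1 contributes step 1 and joins at step 4.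

Step 6 (key step). The most likely failure is loss of enantiocontrol: the electron-rich benzylic ether may shift the insertion towards stepwise hydride transfer through a zwitterion that closes with little facial bias, or the sense of induction may be opposite to the one assumed. Incomplete equilibration to trans and carbene dimerisation are lesser risks. The fallback replaces catalyst control by double stereodifferentiation with a removable chiral ester; it sets out from 6 and comes back at 11.
- Ethyl (S)-lactate would be heated with pyrrolidine to give (2S)-2-hydroxy-1-(pyrrolidin-1-yl)propan-1-one F1.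
- Acylation with bromoacetyl bromide and pyridine would give (2S)-1-oxo-1-(pyrrolidin-1-yl)propan-2-yl 2-bromoacetate F2.
- N,N'-Ditosylhydrazine and DBU would convert it into (2S)-1-oxo-1-(pyrrolidin-1-yl)propan-2-yl 2-diazoacetate F3.
- Coupling of F3 with 6 under the conditions of step 5 would give (2S)-1-oxo-1-(pyrrolidin-1-yl)propan-2-yl 2-diazo-2-[5-(1,3-dioxolan-2-yl)-3-methoxy-2-{[3,5-dimethoxy-4-(triisopropylsilyloxy)benzyl]oxy}phenyl]acetate F4.
- Insertion would use the matched enantiomer of Rh2(DOSP)4 (dirhodium tetrakis[N-(4-dodecylphenylsulfonyl)prolinate]), followed by DBU equilibration. This would give (2S)-1-oxo-1-(pyrrolidin-1-yl)propan-2-yl (2S,3S)-trans-2-[3,5-dimethoxy-4-(triisopropylsilyloxy)phenyl]-5-(1,3-dioxolan-2-yl)-7-methoxy-2,3-dihydrobenzofuran-3-carboxylate F5.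
- The stereoisomers of F5 are diastereomers and could be separated by chromatography or crystallisation.
- LiBH4 reduction of F5 releases the auxiliary and gives 11, which continues through the acid stage of step 7.

Step 5. The bulky ortho ether may slow the coupling at palladium, so that palladium-mediated decomposition of the diazoacetate (carbene dimerisation) or loss of N2 from the product outruns it. The fallback builds the C–C bond first and introduces the diazo group afterwards, which also removes ethyl diazoacetate from the route; it sets out from 6 and comes back at 8.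
- Palladium-catalysed arylation of the Reformatsky reagent BrZnCH2CO2Et (Pd2(dba)3, XPhos, THF, 40 to 60 °C) would give ethyl 2-[5-(1,3-dioxolan-2-yl)-3-methoxy-2-{[3,5-dimethoxy-4-(triisopropylsilyloxy)benzyl]oxy}phenyl]acetate F6.
- Regitz diazo transfer with 4-acetamidobenzenesulfonyl azide and DBU in MeCN would convert F6 into 8.

Step 4. The phenoxide is flanked by iodine and methoxy and may displace slowly, so the activated, electron-rich benzylic alcohol could instead alkylate the reduced azodicarboxylate or ionise and self-condense. The fallback separates activation from ether formation; it sets out from 5 and comes back at 6.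
- Appel bromination (CBr4, PPh3, CH2Cl2, 0 °C) would give [4-(bromomethyl)-2,6-dimethoxyphenoxy]triisopropylsilane F7, used at once.
- Williamson alkylation of 2 with F7 (K2CO3, acetone, rt) would give 6.

Step 8. Hot amine base may partly strip the silyl group, and the resulting phenoxide could open the dihydrofuran through a quinone methide; acylation of the CH2OH group by malonic acid or incomplete decarboxylation are further risks. The fallback installs the side chain by a neutral olefination at ambient temperature; it sets out from 12 and comes back at 14.
- Wittig reaction with allyl (triphenylphosphoranylidene)acetate (CH2Cl2, rt) would give prop-2-en-1-yl (E)-3-[(2S,3R)-2-[3,5-dimethoxy-4-(triisopropylsilyloxy)phenyl]-3-(hydroxymethyl)-7-methoxy-2,3-dihydrobenzofuran-5-yl]prop-2-enoate F8.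
- Deallylation with Pd(PPh3)4 and morpholine in THF at rt would give 14.

## Further compounds

F1 | step 6 | (2S)-2-hydroxy-1-(pyrrolidin-1-yl)propan-1-one | C[C@H](O)C(=O)N1CCCC1
F2 | step 6 | (2S)-1-oxo-1-(pyrrolidin-1-yl)propan-2-yl 2-bromoacetate | C[C@H](OC(=O)CBr)C(=O)N1CCCC1
F3 | step 6 | (2S)-1-oxo-1-(pyrrolidin-1-yl)propan-2-yl 2-diazoacetate | C[C@H](OC(=O)C=[N+]=[N-])C(=O)N1CCCC1
F4 | step 6 | (2S)-1-oxo-1-(pyrrolidin-1-yl)propan-2-yl 2-diazo-2-[5-(1,3-dioxolan-2-yl)-3-methoxy-2-{[3,5-dimethoxy-4-(triisopropylsilyloxy)benzyl]oxy}phenyl]acetate | C[C@H](OC(=O)C(=[N+]=[N-])c1cc(C2OCCO2)cc(OC)c1OCc1cc(OC)c(O[Si](C(C)C)(C(C)C)C(C)C)c(OC)c1)C(=O)N1CCCC1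
F5 | step 6 | (2S)-1-oxo-1-(pyrrolidin-1-yl)propan-2-yl (2S,3S)-trans-2-[3,5-dimethoxy-4-(triisopropylsilyloxy)phenyl]-5-(1,3-dioxolan-2-yl)-7-methoxy-2,3-dihydrobenzofuran-3-carboxylate | COc1cc([C@H]2Oc3c(OC)cc(C4OCCO4)cc3[C@@H]2C(=O)O[C@@H](C)C(=O)N2CCCC2)cc(OC)c1O[Si](C(C)C)(C(C)C)C(C)C
F6 | step 5 | ethyl 2-[5-(1,3-dioxolan-2-yl)-3-methoxy-2-{[3,5-dimethoxy-4-(triisopropylsilyloxy)benzyl]oxy}phenyl]acetate | CCOC(=O)Cc1cc(C2OCCO2)cc(OC)c1OCc1cc(OC)c(O[Si](C(C)C)(C(C)C)C(C)C)c(OC)c1
F7 | step 4 | [4-(bromomethyl)-2,6-dimethoxyphenoxy]triisopropylsilane | COc1cc(CBr)cc(OC)c1O[Si](C(C)C)(C(C)C)C(C)C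
F8 | step 8 | prop-2-en-1-yl (E)-3-[(2S,3R)-2-[3,5-dimethoxy-4-(triisopropylsilyloxy)phenyl]-3-(hydroxymethyl)-7-methoxy-2,3-dihydrobenzofuran-5-yl]prop-2-enoate | COc1cc([C@H]2Oc3c(OC)cc(/C=C/C(=O)OCC=C)cc3[C@@H]2CO)cc(OC)c1O[Si](C(C)C)(C(C)C)C(C)C
A1 | alternative 1 | methyl (2S,3R)-trans-7-bromo-2-[3,5-dimethoxy-4-(methoxymethoxy)phenyl]-3-[(methoxymethoxy)methyl]-2,3-dihydrobenzofuran-5-carboxylate | COc1cc([C@H]2Oc3c(Br)cc(C(=O)OC)cc3[C@@H]2COCOC)cc(OC)c1OCOC
A2 | alternative 1 | (4R,5S)-5-[3,5-dimethoxy-4-(methoxymethoxy)phenyl]-4-[(methoxymethoxy)methyl]oxolan-2-one | COc1cc([C@H]2OC(=O)C[C@@H]2COCOC)cc(OC)c1OCOC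
A3 | alternative 1 | methyl 3-bromo-2-oxo-2H-pyran-5-carboxylate | COC(=O)C1=COC(=O)C(Br)=C1
A4 | alternative 2 | 2-[(2S,3S)-3-allyl-2-[3,5-dimethoxy-4-(triisopropylsilyloxy)phenyl]-5-(1,3-dioxolan-2-yl)-7-methoxy-2,3-dihydrobenzofuran-2-yl]-4,4,5,5-tetramethyl-1,3,2-dioxaborolane (aryl and allyl trans) | COc1cc([C@@]2(B3OC(C)(C)C(C)(C)O3)Oc3c(OC)cc(C4OCCO4)cc3[C@@H]2CC=C)cc(OC)c1O[Si](C(C)C)(C(C)C)C(C)C
A5 | alternative 2 | 2-(7-methoxy-1-benzofuran-5-yl)-1,3-dioxolane | COc1cc(C2OCCO2)cc2ccoc12
A6 | alternative 2 | 2-[3,5-dimethoxy-4-(triisopropylsilyloxy)phenyl]-4,4,5,5-tetramethyl-1,3,2-dioxaborolane | COc1cc(B2OC(C)(C)C(C)(C)O2)cc(OC)c1O[Si](C(C)C)(C(C)C)C(C)C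
A7 | alternative 3 | (2S,3R)-trans-5-bromo-2-(4-hydroxy-3,5-dimethoxyphenyl)-3-(hydroxymethyl)-7-methoxy-2,3-dihydrobenzofuran | COc1cc([C@H]2Oc3c(OC)cc(Br)cc3[C@@H]2CO)cc(OC)c1O
A8 | alternative 3 | (2R)-2-(5-bromo-2-hydroxy-3-methoxyphenyl)-3-(4-hydroxy-3,5-dimethoxyphenyl)propan-1-ol | COc1cc(C[C@@H](CO)c2cc(Br)cc(OC)c2O)cc(OC)c1O
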